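Follow each unit of substrate through the steps below and count what every added step takes from the target.

    substrate ⇌ tight pair (K1 = 0.0048, k1 = 0.0254 h⁻¹, Ea1 = 110 kJ mol⁻¹, ΔH1 = −37.0 kJ mol⁻¹)
    tight pair ⇌ loose pair (K2 = 0.18, k2 = 423 h⁻¹, Ea2 = 74.0 kJ mol⁻¹, ΔH2 = −81.0 kJ mol⁻¹)
    coupling partner + tight pair → target (k3 = 52.9 L mol⁻¹ h⁻¹, Ea3 = 50.0 kJ mol⁻¹)
    coupling partner + loose pair → isomer of the product (k4 = 1340 L mol⁻¹ h⁻¹, Ea4 = 35.0 kJ mol⁻¹)
    substrate + tight pair → side product A (k5 = 0.0472 L mol⁻¹ h⁻¹, Ea5 = 68.0 kJ mol⁻¹)
    tight pair → side product B (k6 = 0.863 h⁻¹, Ea6 = 82.0 kJ mol⁻¹)
    (constants at 25 °C)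

| setting | gamma | eta | beta | zeta |
|---|---|---|---|---|
| substrate | 1.5 M | 1.5 M | 1.5 M | 1.5 M |
| coupling partner | 1.20 equiv | 1.20 equiv | 1.20 equiv | 1.20 equiv |
| temperature | 25 °C | 0 °C | 75 °C | 50 °C |
| time | 10 d | 10 d | 10 d | 10 d |

- a species is counted by the substrate in it: one side product A counts as two
- the list of constants is for 25 °C, to be carried to other temperatures by the activation energies and enthalpies

- the flask that comes out highest in amount of target, in percent of the substrate charged, or "all alike" when all lie within 1.5 percentage points (gamma / eta / beta / zeta / all alike)
- target at the end, in percent of the substrate charged, gamma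
- target at the end, in percent of the substrate charged, eta
- target at the end, in percent of the substrate charged, beta
- target at the end, in percent of the substrate charged, zeta

- Start with the main road alone: substrate enters as tight pair, and coupling partner takes tight pair to target. In gamma, tight pair returns to substrate at 5.29 h⁻¹ and is captured at 95.2 h⁻¹ at the start, so capture wins and entry into tight pair serves as the rate-limiting step. Reckoned as a first-order decay of substrate, the converted fraction comes to 99.8% in gamma and, with the activation energy carried to 0 °C, to 9.97% in eta. On this road, target equals that fraction.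

- Now add loose pair, which goes to isomer when partner captures it before it returns. Freeze the partner at its level once half of the conversion is done: 95.8% of its charge in eta and 58.4% in gamma.

- In eta, the constants for passage into loose pair, capture to target and capture to isomer carry to 27.5 h⁻¹, 8.35 L mol⁻¹ h⁻¹ and 368 L mol⁻¹ h⁻¹. Loose pair in eta returns at 7.69 h⁻¹ and is captured at 635 h⁻¹, so capture wins.

- The ratio for eta comes to 1.89. This is the isomer-per-target ratio, a selectivity factor: passage into loose pair divided by capture of tight pair, times the share of loose pair captured rather than returned. Gamma gives 2.85, which lowers its hand figure for target from 99.8% to 25.9%.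

- Last comes side product B, counted per target as its constant over capture of tight pair; side product A starts at 7.44 × 10⁻⁴ per target in gamma and is dropped. Gamma then reckons to 25.8%, and eta, reckoned without side product B, to 3.45%.

- Beta is taken as fully converted, with partner frozen at 58.3%. Its four constants carry to 30800 h⁻¹, 958 L mol⁻¹ h⁻¹, 10200 L mol⁻¹ h⁻¹ and 99.8 h⁻¹. The isomer ratio drops to 0.0175, side product B stands at 0.0992 per target, and the hand figure is 89.5%. Zeta is not reckoned by hand.

- The forecast names beta, with 25.7% for gamma, 3.45% for eta, 88% for beta and 78% for zeta: “Heating shifts the strongly exothermic tight-to-loose equilibrium back towards the tight pair”. Its beta figure lies below the hand figure.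

- The simulation gives beta as the highest flask, with 25.7% in gamma, 3.45% in eta, 88.7% in beta and 78.4% in zeta.

- Beta owes its target to the backward run from loose pair to tight pair: without that run it ends at 3.15% instead of 88.7%, and the isomer-per-target ratio with the return struck out, 30.6, leaves 3.15% by hand. Eta's simulated ratio is 1.89 against the reckoned 1.89. The neighbour flask, eta at 2.5 M with the same equivalents, holds more partner per litre; the same ratio reckons there to 1.14, lower than in eta, and that flask ends with 4.65% of target.

Its constants are those of an exercise; the flask was simulated.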